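## Structural features

The target is a benzenoid ansa-lactam. A 15-carbon chain (C1 = lactam carbonyl, C15 = benzylic CH2) spans the meta positions C20 (nitrogen) and C16 of a para-aminophenol ring, ring A (C16 to C21), whose free hydroxyl sits on C17, ortho to C16. This closes a 19-membered ring. The chain holds two stereo-clusters. C6 (OMe) and C7 (carbamate) are syn and lie next to the (E)-C8=C9 trisubstituted alkene. C10 (Me), C11 (OH) and C12 (OMe) are syn then anti, and the lone C14 methyl follows after the C13 methylene. A second (E)-trisubstituted alkene, C2=C3, is conjugated with the lactam. The fragile groups are the allylic primary carbamate on C7, the para-acylaminophenol (oxidation to a quinone imine), and any free para-aminophenol met on the way. The real difficulty is threefold: the C14 methyl has no neighbouring functional group to control it, the aryl–C15 bond must be made regioselectively, and the large ring must be closed through a weakly nucleophilic aniline. The key step uses the 1,5-relationship between the C11 oxygen and C15. Joining them gives the ring O–C11–C12–C13–C14–C15, which holds C11, C12 and C14 on one chair, and the four carbons C12 to C15 are those of a furan that carries ring A on C15. Because C15 is benzylic and ortho to the C17 oxygen, the C15–O bond can be cleaved again by hydrogenolysis, so the template leaves no trace.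

## Logic of the disconnections

36 ⇐ 35 ⇐ 33. The last bonds cut are the two O–Si bonds (O11, O17) and the C–O bond of the carbamate on O7. The allylic carbamate is the most labile group, so it goes on last, onto the only free hydroxyl of 33. This leaves a macrocycle with one reactive site. The demand is that carbamoylation and fluoride desilylation do not ionise the C7–O bond.

33 ⇐ 32. The N–C1 amide bond is cut. It is the one ring bond whose formation creates neither a stereocentre nor an alkene geometry. The gain is an acyclic amino acid. The forward step must acylate an aniline at high dilution and prefer nitrogen over the free C7 hydroxyl.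

32 ⇐ 30 ⇐ 24 + 28. The C3–C4 bond is cut between an sp3 and an sp2 carbon. C4 then becomes the terminus of a vinyl group in 24, and the (E)-C2=C3 unit arrives with fixed geometry in 28. Nitrogen and C1 carry tert-butyl-based groups, so one silyl triflate treatment frees both ends of 30. The demand is hydroboration of the vinyl group only, not of C8=C9. 28 goes back through 27 and 26 to 25.

24 ⇐ 23. The C6–C7 bond is cut. Both C6 and C7 come from one reagent-controlled addition of a three-carbon methoxyallyl unit to the C7 aldehyde of 23. The gain is two stereocentres and the C4/C5 handle in one step. The demand is syn selectivity and reagent control that overrides the distant C10 centre.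

23 ⇐ 22 ⇐ 21 ⇐ 20 ⇐ 19. The C8=C9 bond is cut to the C9 aldehyde 22 and a stabilised ylide. 22 is traced back through oxidation-level and protecting-group changes to 19. The three silyl ethers of 20 differ enough (primary alkyl, hindered secondary alkyl, aryl) for acid to remove only the primary one. The demand is (E) selectivity and no epimerisation at C10.

19 ⇐ 17. In the retrosynthetic sense the O11–C15 bond is added, NHBoc becomes NO2 and the phenol becomes its benzyl ether. This places C11, C12 and C14 on one six-membered ring and masks the oxidisable aminophenol. The forward step must cleave a cyclic benzylic ether by hydrogenolysis, which the ortho oxygen on C17 has to assist.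

17 ⇐ 16 ⇐ 15 ⇐ 14 ⇐ 13. The O-methyl group, the two hydrogens on C13/C14, the hydrogen on C12 and the hydrogen on C15 are removed in turn. Each forward step is steered by the single centre C11 on a half-chair: C15–H cis, C12–O trans, and C14–Me set by delivery of H2 from the C12 hydroxyl.

13 ⇐ 11 (key). The O11–C15 bond is cut and the pyranone contracts to a furan. C12 to C15, with oxygen on C12 and C15 and unsaturation at C13=C14, are a furan in a higher oxidation state. The gain is a flat aromatic precursor with only C10 and C11 as stereocentres. The demand is oxidation of the furan alone.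

11 ⇐ 10 ⇐ 9 ⇐ 6 + 7. The C10–C11 bond is cut as an aldol bond. An auxiliary-controlled syn-aldol sets both centres at once, where acylation of the furan followed by reduction of an α-chiral ketone would have to override substrate bias. The gain is the achiral aldehyde 6 and the commercial imide 7. The demand is compatibility of the boron aldol with the nitroarene.

6 ⇐ 4 ⇐ 2 + 3, and 2 ⇐ 1. The C11–C12 bond is cut (formylation) and then the C15–C16 bond (decarboxylative arylation). The carboxyl group of 3 fixes the arylation site and its methyl group becomes the C14 methyl. The demand is that the ortho-substituted bromide 2 couples and that formylation takes the one free α-position.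

## Other disconnections considered

Alternative 1: Ring A is taken apart at C16–C17 and C20–C21. The seco compound A1 ends in an N-(furan-2-yl) amide at C1 and in a C15–C16≡C21 alkynyl phenyl sulfone. Heating A1 in dilute solution would give an intramolecular Diels–Alder adduct. The amide nitrogen then opens the oxygen bridge and tautomerisation gives the phenol A2, so the benzene ring and the lactam ring form together.
- In favour: the para N/O pattern of ring A is written into the furan. The sulfone polarises the alkyne so that the nucleophilic furan carbon (future C17) meets C16. No aniline has to be acylated late.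
- Against: the tether is so long that the cycloaddition gains little from being intramolecular, and it must outrun decomposition of the electron-rich amidofuran. The sulfone on C21 must then be removed reductively next to an unsaturated amide and an allylic carbamate. Because the arene does not exist until the end, it cannot serve as a handle for C11 to C15, which need a separate acyclic solution.
- Comparison: this alternative builds what the chosen plan buys (the arene) and leaves open what the chosen plan solves (C11, C12, C14). It is mechanistically the more ambitious. It is better in convergence, since ring A and the macrocycle arise in one step, and it avoids the nitro, benzyl and Boc handling. In step count the two are expected to be about equal once desulfonylation and an independent C10–C14 synthesis are added.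

Alternative 2: The N–C20 bond is cut. The seco compound A3 carries a primary amide at C1 and an aryl bromide at C20. CuI (copper iodide) with N,N'-dimethylethylenediamine and K2CO3 in hot toluene at high dilution would close the ring to A4 by a Goldberg-type amidation.
- In favour: the nitrogen enters as a simple primary amide and needs no protecting group. The aryl bromide is inert during chain assembly. Aryl–nitrogen coupling does not depend on the nucleophilicity of an aniline.
- Against here: a C20 bromide cannot pass through the chosen route. The hydrogenation that opens the pyran would remove it, and the decarboxylative arylation would have to tell two halides apart. The C7 carbamate must wait until after ring closure, because its NH2 would compete for the aryl group, and the methoxymethyl ether on O17 needs acid at the end.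
- Comparison: on the ring-closing event itself this alternative is the better one. It needs no activated ester, has no competition from the C7 hydroxyl, and saves the Boc group. On structure it conflicts with the hydrogenolytic template opening, so adopting it would mean a non-reductive route to C11–C15. Step economy is about equal: the saved N-protection is offset by making the primary amide.

Alternative 3: The C4=C5 bond is cut. The substrate A5 is the anilide of (E)-2-methylpenta-2,4-dienoic acid and carries a vinyl group on C6. The second-generation Grubbs catalyst at high dilution would give the 4,5-didehydro lactam A6 with loss of ethylene. Diimide would then saturate C4=C5, which gives 35 of the chosen route.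
- In favour: the amide is made intermolecularly. The C6 vinyl group is what step 17 delivers, so A5 branches from 24 and needs neither the iodoacrylate branch (steps 18 to 20) nor the cross-coupling. The geometry of the new alkene does not matter.
- Against: the ruthenium carbene must engage the terminal diene carbon and a vinyl group next to a methoxy-bearing carbon. If it engaged C2=C3 instead it would excise two carbons. Diimide must pick the disubstituted alkene of a conjugated dienamide over two trisubstituted alkenes.
- Comparison: in step economy this alternative is better by about three steps, and structurally it is fully compatible with the key step of the chosen plan. Mechanistically it carries two selectivity questions (metathesis site, diimide site) where the lactamisation carries one (N against O acylation). That is why the lactamisation is kept.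

Key step: step 7

Remark on the chemistry: target numbering (C1 = lactam carbonyl, C15 = benzylic carbon, C16–C21 = ring A) is used for all intermediates. 13 is drawn as one anomer, and both anomers and the open-chain tautomer converge in step 8. TBS = tert-butyldimethylsilyl.

## Route

Step 1
Reactants: 1 2-bromo-4-nitrophenol
Product: 2 1-(benzyloxy)-2-bromo-4-nitrobenzene
Conditions: BnBr, K2CO3, DMF, rt
Reagents that add atoms: benzyl bromide, BrCc1ccccc1
Why: Williamson ether synthesis on an acidic nitrophenol; the benzyl group masks O17 until the hydrogenation of step 12, where it is lost without an extra step.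

Step 2
Reactants: 2 1-(benzyloxy)-2-bromo-4-nitrobenzene; 3 3-methylfuran-2-carboxylic acid
Product: 4 2-[2-(benzyloxy)-5-nitrophenyl]-3-methylfuran
Conditions: Pd[P(t-Bu)3]2 (5 mol %), n-Bu4NCl, Cs2CO3, DMF, 170 °C (microwave)
Reagents that add atoms: none
Why: Decarboxylative cross-coupling of a heteroaromatic carboxylic acid with an aryl bromide: zerovalent palladium inserts into the activated C–Br bond, the furan carboxylate is palladated at the ipso carbon with loss of CO2, and reductive elimination forms C15–C16. The carboxyl group fixes the arylation site and the adjacent methyl group (future C14 methyl) blocks the neighbouring position.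

Step 3
Reactants: 4 2-[2-(benzyloxy)-5-nitrophenyl]-3-methylfuran
Product: 6 5-[2-(benzyloxy)-5-nitrophenyl]-4-methylfuran-2-carbaldehyde, via iminium salt 5 (not isolated)
Conditions: POCl3, DMF, 0 to 50 °C; then aq NaOAc
Reagents that add atoms: N,N-dimethylformamide, CN(C)C=O; water, O
Why: Vilsmeier–Haack formylation at the only free α-position of the furan (C12), which brings in C11; the nitro-deactivated benzene ring should not react.

Step 4
Reactants: 6 5-[2-(benzyloxy)-5-nitrophenyl]-4-methylfuran-2-carbaldehyde; 7 (R)-4-benzyl-3-propanoyl-1,3-oxazolidin-2-one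
Product: 9 (R)-4-benzyl-3-[(2R,3R)-3-{5-[2-(benzyloxy)-5-nitrophenyl]-4-methylfuran-2-yl}-3-hydroxy-2-methylpropanoyl]-1,3-oxazolidin-2-one, via boron enolate 8 (not isolated)
Conditions: Bu2BOTf, i-Pr2NEt, CH2Cl2, −78 to 0 °C; then 6, −78 to 0 °C; pH 7 buffer, MeOH, H2O2, 0 °C
Reagents that add atoms: none
Why: Evans syn-aldol reaction: the (Z)-boron enolate 8 adds through a closed chair transition state on the face away from the auxiliary benzyl group, which sets C10 and C11 together (syn; 10S,11R in target terms) by auxiliary control.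

Step 5
Reactants: 9 the aldol adduct
Product: 10 (1R,2S)-1-{5-[2-(benzyloxy)-5-nitrophenyl]-4-methylfuran-2-yl}-2-methylpropane-1,3-diol
Conditions: LiBH4, MeOH (1 equiv), THF, 0 °C
Reagents that add atoms: none
Why: Reductive removal of the oxazolidinone from an N-acyl imide; LiBH4 reduces the exocyclic carbonyl to the C9 carbinol and should leave the aromatic nitro group and both stereocentres untouched.

Step 6
Reactants: 10 the 1,3-diol
Product: 11 (1R,2S)-1-{5-[2-(benzyloxy)-5-nitrophenyl]-4-methylfuran-2-yl}-3-[(tert-butyldimethylsilyl)oxy]-2-methylpropan-1-ol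
Conditions: TBSCl, imidazole, CH2Cl2, 0 °C
Reagents that add atoms: tert-butyldimethylsilyl chloride, CC(C)(C)[Si](C)(C)Cl
Why: Selective silylation of the primary C9 hydroxyl over the hindered secondary furyl carbinol, which must stay free to close the ring in step 7.

Step 7
Reactants: 11 the furyl carbinol (C9 OTBS, C10 S, C11 R)
Product: 13 (2R,6R)-6-[2-(benzyloxy)-5-nitrophenyl]-2-[(2S)-1-{[tert-butyl(dimethyl)silyl]oxy}propan-2-yl]-6-hydroxy-5-methyl-2H-pyran-3(6H)-one (hydroxyl on C15 trans to the C11 side chain), via Z-ene-dione 12 (not isolated)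
Conditions: NBS, NaHCO3, NaOAc, THF–H2O (4:1), 0 °C
Reagents that add atoms: water, O
Why: Achmatowicz rearrangement: NBS transfers Br+ to an α-carbon of the furan, water adds at the other α-carbon, and loss of HBr opens the resulting 2,5-dihydrofuran to the (Z)-ene-dione 12 with carbonyls at C12 and C15. The C11 hydroxyl then adds to the C15 aryl ketone in a 6-exo-trig hemiketalisation, which forms the O–C15 bond and the six-membered pyranone. The closest known reaction type is this rearrangement of 5-substituted furfuryl alcohols, including 5-aryl cases. The one new stereocentre, the C15 hemiketal, is under thermodynamic control (anomeric hydroxyl axial, aryl group pseudo-equatorial and cis to the C11 side chain); it is temporary, because step 8 removes it through a planar cation. The step needs oxidation of the furan only, and the furan is the sole electron-rich π-system beside a nitro-deactivated arene, a benzyl ether and a silyl ether. The buffer keeps HBr from cleaving the silyl ether or enolising the new ketone towards C11, so C10 and C11 should pass unchanged.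

Step 8
Reactants: 13 the hemiketal pyranone
Product: 14 (2R,6R)-6-[2-(benzyloxy)-5-nitrophenyl]-2-[(2S)-1-{[tert-butyl(dimethyl)silyl]oxy}propan-2-yl]-5-methyl-2H-pyran-3(6H)-one (2,6-cis)
Conditions: Et3SiH, CF3CO2H, CH2Cl2, −45 °C
Reagents that add atoms: none
Why: Ionic reduction of the hemiketal: acid ionises C15–OH to the aryl-stabilised cyclic oxocarbenium ion and Et3SiH adds axially, which leaves the aryl group pseudo-equatorial and cis to the C11 side chain. The low temperature protects the primary silyl ether.

Step 9
Reactants: 14 the cis-dihydropyranone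
Product: 15 (2R,3S,6R)-6-[2-(benzyloxy)-5-nitrophenyl]-2-[(2S)-1-{[tert-butyl(dimethyl)silyl]oxy}propan-2-yl]-5-methyl-3,6-dihydro-2H-pyran-3-ol (hydroxyl trans to the C11 side chain)
Conditions: NaBH4, CeCl3·7H2O, MeOH–CH2Cl2, −78 °C
Reagents that add atoms: none
Why: Luche 1,2-reduction: hydride enters the C12 carbonyl axially, anti to the axial C11–H, so it is the new hydroxyl (not the hydride) that ends trans to the C11 side chain, which is the 12S configuration. CeCl3 suppresses conjugate reduction.

Step 10
Reactants: 15 the allylic alcohol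
Product: 16 (2R,3S,5S,6R)-6-[2-(benzyloxy)-5-nitrophenyl]-2-[(2S)-1-{[tert-butyl(dimethyl)silyl]oxy}propan-2-yl]-5-methyloxan-3-ol (C14 methyl cis to the aryl group)
Conditions: H2 (1 bar), [Ir(cod)(PCy3)(py)]PF6 (5 mol %), CH2Cl2, rt
Reagents that add atoms: none
Why: Hydroxyl-directed homogeneous hydrogenation of a cyclic allylic alcohol: the cationic iridium centre binds the C12 hydroxyl and delivers H2 to the alkene face that carries it, opposite the C11 side chain and the C15 aryl group, so the C14 methyl ends cis to the aryl group (14R of the target). Saturating the alkene on the closed ring before any palladium step avoids the risk that the allylic and benzylic C15–O bond cleaves first and control of C14 is lost; the iridium catalyst should leave C–O bonds, the nitro group and the benzyl ether intact.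

Step 11
Reactants: 16 the oxan-3-ol
Product: 17 tert-butyl{(2S)-2-[(2R,3S,5S,6R)-6-(2-benzyloxy-5-nitrophenyl)-3-methoxy-5-methyloxan-2-yl]propoxy}dimethylsilane
Conditions: Me3OBF4, 1,8-bis(dimethylamino)naphthalene, 4 Å MS, CH2Cl2, 0 °C to rt
Reagents that add atoms: trimethyloxonium tetrafluoroborate, C[O+](C)C.F[B-](F)(F)F
Why: O-Methylation of a hindered secondary alcohol under non-basic conditions, which avoids alkoxide chemistry next to the nitroarene and keeps the silyl ether.

Step 12
Reactants: 17 the methoxy-oxane
Product: 19 tert-butyl N-{4-hydroxy-3-[(2R,4S,5R,6S)-7-{[tert-butyl(dimethyl)silyl]oxy}-5-hydroxy-4-methoxy-2,6-dimethylheptyl]phenyl}carbamate, via ring-opened aminophenol 18 (not isolated)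
Conditions: H2 (4 bar), Pd(OH)2/C, MeOH–EtOAc–AcOH, rt; filter under Ar; then Boc2O, THF, rt
Reagents that add atoms: di-tert-butyl dicarbonate, CC(C)(C)OC(=O)OC(=O)OC(C)(C)C
Why: Heterogeneous hydrogenation reduces the nitro group and cleaves the O-benzyl ether; the ring C15–O bond, benzylic and ortho to the freed C17 phenol, then undergoes acid-assisted hydrogenolysis (known for 2-aryltetrahydropyrans), which returns the C11 hydroxyl and the C15 methylene without touching a stereocentre. Boc2O acylates only the aniline nitrogen, so the air-sensitive aminophenol 18 is never isolated.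

Step 13
Reactants: 19 the N-Boc aminophenol
Product: 20 tert-butyl N-{4-[(tert-butyldimethylsilyl)oxy]-3-[(2R,4S,5R,6S)-5,7-bis{[tert-butyl(dimethyl)silyl]oxy}-4-methoxy-2,6-dimethylheptyl]phenyl}carbamate
Conditions: TBSOTf, 2,6-lutidine, CH2Cl2, −78 to −40 °C
Reagents that add atoms: tert-butyldimethylsilyl trifluoromethanesulfonate, CC(C)(C)[Si](C)(C)OS(=O)(=O)C(F)(F)F
Why: Silylation of the phenol and of the hindered C11 hydroxyl with a silyl triflate; the low temperature keeps the N-Boc group from being converted into its silyl carbamate.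

Step 14
Reactants: 20 the tris-silyl ether
Product: 21 tert-butyl N-{4-[(tert-butyldimethylsilyl)oxy]-3-[(2R,4S,5R,6S)-5-{[tert-butyl(dimethyl)silyl]oxy}-7-hydroxy-4-methoxy-2,6-dimethylheptyl]phenyl}carbamate
Conditions: CSA (cat.), MeOH–CH2Cl2, 0 °C
Reagents that add atoms: none
Why: Acid-catalysed methanolysis removes the primary alkyl silyl ether much faster than the hindered secondary one at C11 or the aryl silyl ether, which is the more acid-stable of the three.

Step 15
Reactants: 21 the C9 alcohol
Product: 22 tert-butyl N-{4-[(tert-butyldimethylsilyl)oxy]-3-[(2R,4S,5R,6R)-5-{[tert-butyl(dimethyl)silyl]oxy}-4-methoxy-2,6-dimethyl-7-oxoheptyl]phenyl}carbamate (C9 aldehyde; C10 geometry unchanged)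
Conditions: Dess–Martin periodinane, NaHCO3, CH2Cl2, 0 °C to rt
Reagents that add atoms: none
Why: Dess–Martin oxidation of a primary alcohol under buffered, non-enolising conditions, so the α-stereocentre C10 should not epimerise.

Step 16
Reactants: 22 the C9 aldehyde
Product: 23 tert-butyl N-{4-[(tert-butyldimethylsilyl)oxy]-3-[(2R,4S,5R,6S,7E)-5-{[tert-butyl(dimethyl)silyl]oxy}-4-methoxy-2,6,8-trimethyl-9-oxonon-7-en-1-yl]phenyl}carbamate (C7 aldehyde; E C8=C9)
Conditions: Ph3P=C(Me)CHO, toluene, 90 °C
Reagents that add atoms: 2-(triphenylphosphoranylidene)propanal, CC(C=O)=P(c1ccccc1)(c1ccccc1)c1ccccc1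
Why: Wittig reaction with a stabilised formyl ylide, which should give the (E)-trisubstituted enal directly (C8 methyl and C7 in one step); the enal product is much less reactive towards the ylide than the starting aldehyde.

Step 17
Reactants: 23 the enal
Product: 24 tert-butyl N-{4-[(tert-butyldimethylsilyl)oxy]-3-[(2R,4S,5R,6S,7E,9S,10S)-5-{[tert-butyl(dimethyl)silyl]oxy}-9-hydroxy-4,10-dimethoxy-2,6,8-trimethyldodeca-7,11-dien-1-yl]phenyl}carbamate (C6 OMe, C7 OH syn; vinyl group = C5/C4)
Conditions: CH2=CHCH2OMe, s-BuLi, THF, −78 °C; (+)-Ipc2BOMe; BF3·OEt2; then 23, −78 °C; ethanolamine work-up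
Reagents that add atoms: allyl methyl ether, COCC=C
Why: Asymmetric γ-methoxyallylboration: the (Z)-γ-methoxyallyl-diisopinocampheylborane made in the flask adds through a closed chair transition state, so the Z geometry gives the syn methoxy alcohol. The isopinocampheyl groups derived from (−)-α-pinene direct attack to the Re face of the aldehyde (7S), hence 6S,7S by reagent control.

Step 18
Reactants: 25 diethyl methylmalonate
Product: 26 diethyl 2-(diiodomethyl)-2-methylmalonate
Conditions: NaH, CHI3, Et2O, reflux
Reagents that add atoms: iodoform, IC(I)I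
Why: C-Diiodomethylation of the sodium malonate enolate with iodoform (capture of diiodocarbene), a known entry to 3-iodomethacrylic acid derivatives.

Step 19
Reactants: 26 diethyl 2-(diiodomethyl)-2-methylmalonate
Product: 27 (E)-3-iodo-2-methylprop-2-enoic acid
Conditions: KOH, EtOH–H2O, reflux; then HCl
Reagents that add atoms: potassium hydroxide, [K+].[OH-]
Why: Saponification of both esters followed by decarboxylation with loss of iodide gives the (E)-iodoacrylic acid, in which iodine is trans to the carboxyl group.

Step 20
Reactants: 27 (E)-3-iodo-2-methylprop-2-enoic acid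
Product: 28 tert-butyl (E)-3-iodo-2-methylprop-2-enoate
Conditions: Boc2O, DMAP (cat.), t-BuOH, rt
Reagents that add atoms: di-tert-butyl dicarbonate, CC(C)(C)OC(=O)OC(=O)OC(C)(C)C
Why: Mild tert-butyl esterification through the mixed carbonic anhydride; no strong acid or base touches the vinyl iodide.

Step 21
Reactants: 24 the C6 vinyl compound; 28 tert-butyl (E)-3-iodo-2-methylprop-2-enoate
Product: 30 tert-butyl (2E,6S,7S,8E,10S,11R,12S,14R)-15-{5-[(tert-butoxycarbonyl)amino]-2-[(tert-butyldimethylsilyl)oxy]phenyl}-11-[(tert-butyldimethylsilyl)oxy]-7-hydroxy-6,12-dimethoxy-2,8,10,14-tetramethylpentadeca-2,8-dienoate, via B-alkyl borane 29 (not isolated)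
Conditions: 9-BBN (3 equiv), THF, rt; then 28, Pd(dppf)Cl2 (10 mol %), AsPh3, Cs2CO3, DMF–H2O, rt
Reagents that add atoms: none
Why: 9-BBN hydroborates only the monosubstituted alkene (boron on C4) and leaves the trisubstituted C8=C9; the free C7 hydroxyl merely consumes one equivalent as a borinate. B-Alkyl Suzuki–Miyaura coupling (the divalent palladium precatalyst is reduced in the flask to zerovalent palladium) then forms C3–C4 with retention of the (E) geometry of the vinyl iodide.

Step 22
Reactants: 30 the doubly tert-butyl-protected seco compound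
Product: 32 (2E,6S,7S,8E,10S,11R,12S,14R)-15-{5-amino-2-[(tert-butyldimethylsilyl)oxy]phenyl}-11-[(tert-butyldimethylsilyl)oxy]-7-hydroxy-6,12-dimethoxy-2,8,10,14-tetramethylpentadeca-2,8-dienoic acid, via tris-trimethylsilyl intermediate 31 (not isolated)
Conditions: TMSOTf, 2,6-lutidine, CH2Cl2, 0 °C to rt; then MeOH, pH 7 buffer
Reagents that add atoms: none
Why: The silyl triflate converts the N-Boc group and the tert-butyl ester into a silyl carbamate and a silyl ester with loss of isobutene; methanolysis then frees the aniline (after decarboxylation), the acid and the transiently silylated C7 hydroxyl. The medium is buffered by lutidine, so the TBS ethers should survive.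

Step 23
Reactants: 32 the seco amino acid
Product: 33 7-O-decarbamoyl-11,17-bis-O-(tert-butyldimethylsilyl) derivative of 36 (19-membered lactam with free C7 hydroxyl)
Conditions: BOPCl, i-Pr2NEt, toluene (1 mM), 85 °C, slow addition
Reagents that add atoms: none
Why: Macrolactamisation through a mixed phosphinic anhydride, the established way to close ansa-lactams from aniline seco acids; the acid has no α-stereocentre. Nitrogen should win over the C7 hydroxyl, because a lactone through O7 would be an eight-membered ring holding an (E)-alkene and intermolecular acylation is suppressed by dilution.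

Step 24
Reactants: 33 the macrolactam
Product: 35 11,17-bis-O-(tert-butyldimethylsilyl) derivative of 36 (C7 carbamate in place), via N-trichloroacetyl carbamate 34 (not isolated)
Conditions: Cl3CC(O)NCO, CH2Cl2, 0 °C; then neutral Al2O3, rt
Reagents that add atoms: trichloroacetyl isocyanate, O=C=NC(=O)C(Cl)(Cl)Cl
Why: The acyl isocyanate carbamoylates the only free hydroxyl (C7); the trichloroacetyl group is then hydrolysed on Al2O3 under neutral conditions that spare the aryl silyl ether and the allylic C–O bond.

Step 25
Reactants: 35 the bis-silyl ether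
Product: 36 the target (6S,7S,10S,11R,12S,14R; 2E,8E)
Conditions: HF·pyridine, pyridine, THF, 0 °C to rt
Reagents that add atoms: none
Why: Buffered fluoride cleaves the aryl and the hindered C11 silyl ethers; the medium is neither basic enough to attack the carbamate nor acidic enough to ionise the allylic C7–O bond.

## Compound list

1 | 2-bromo-4-nitrophenol | Oc1ccc(cc1Br)[N+](=O)[O-] | starting material
2 | 1-(benzyloxy)-2-bromo-4-nitrobenzene | Brc1cc(ccc1OCc1ccccc1)[N+](=O)[O-] | intermediate
3 | 3-methylfuran-2-carboxylic acid | Cc1ccoc1C(=O)O | starting material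
4 | 2-[2-(benzyloxy)-5-nitrophenyl]-3-methylfuran | Cc1ccoc1-c1cc(ccc1OCc1ccccc1)[N+](=O)[O-] | intermediate
5 | iminium salt of the formylation (dichlorophosphate), formed in the flask | C[N+](C)=Cc1cc(C)c(-c2cc(ccc2OCc2ccccc2)[N+](=O)[O-])o1.[O-]P(=O)(Cl)Cl | intermediate
6 | 5-[2-(benzyloxy)-5-nitrophenyl]-4-methylfuran-2-carbaldehyde | O=Cc1cc(C)c(-c2cc(ccc2OCc2ccccc2)[N+](=O)[O-])o1 | intermediate
7 | (R)-4-benzyl-3-propanoyl-1,3-oxazolidin-2-one | CCC(=O)N1[C@H](Cc2ccccc2)COC1=O | starting material
8 | (Z)-dibutylboron enolate of 7, formed in the flask | C/C=C(\OB(CCCC)CCCC)N1[C@H](Cc2ccccc2)COC1=O | intermediate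
9 | (R)-4-benzyl-3-[(2R,3R)-3-{5-[2-(benzyloxy)-5-nitrophenyl]-4-methylfuran-2-yl}-3-hydroxy-2-methylpropanoyl]-1,3-oxazolidin-2-one | O=C(N1[C@H](Cc2ccccc2)COC1=O)[C@H](C)[C@@H](O)c1cc(C)c(-c2cc(ccc2OCc2ccccc2)[N+](=O)[O-])o1 | intermediate
10 | (1R,2S)-1-{5-[2-(benzyloxy)-5-nitrophenyl]-4-methylfuran-2-yl}-2-methylpropane-1,3-diol | OC[C@H](C)[C@@H](O)c1cc(C)c(-c2cc(ccc2OCc2ccccc2)[N+](=O)[O-])o1 | intermediate
11 | (1R,2S)-1-{5-[2-(benzyloxy)-5-nitrophenyl]-4-methylfuran-2-yl}-3-[(tert-butyldimethylsilyl)oxy]-2-methylpropan-1-ol (precursor of the key step) | CC(C)(C)[Si](C)(C)OC[C@H](C)[C@@H](O)c1cc(C)c(-c2cc(ccc2OCc2ccccc2)[N+](=O)[O-])o1 | intermediate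
12 | (2Z,5R,6S)-1-[2-(benzyloxy)-5-nitrophenyl]-7-[(tert-butyldimethylsilyl)oxy]-5-hydroxy-2,6-dimethylhept-2-ene-1,4-dione, formed in the flask | CC(C)(C)[Si](C)(C)OC[C@H](C)[C@@H](O)C(=O)/C=C(/C)C(=O)c1cc(ccc1OCc1ccccc1)[N+](=O)[O-] | intermediate
13 | (2R,6R)-6-[2-(benzyloxy)-5-nitrophenyl]-2-[(2S)-1-{[tert-butyl(dimethyl)silyl]oxy}propan-2-yl]-6-hydroxy-5-methyl-2H-pyran-3(6H)-one (product of the key step) | CC(C)(C)[Si](C)(C)OC[C@H](C)[C@H]1O[C@@](O)(c2cc(ccc2OCc2ccccc2)[N+](=O)[O-])C(C)=CC1=O | intermediate
14 | (2R,6R)-6-[2-(benzyloxy)-5-nitrophenyl]-2-[(2S)-1-{[tert-butyl(dimethyl)silyl]oxy}propan-2-yl]-5-methyl-2H-pyran-3(6H)-one (2,6-cis) | CC(C)(C)[Si](C)(C)OC[C@H](C)[C@H]1O[C@@H](c2cc(ccc2OCc2ccccc2)[N+](=O)[O-])C(C)=CC1=O | intermediate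
15 | (2R,3S,6R)-6-[2-(benzyloxy)-5-nitrophenyl]-2-[(2S)-1-{[tert-butyl(dimethyl)silyl]oxy}propan-2-yl]-5-methyl-3,6-dihydro-2H-pyran-3-ol | CC(C)(C)[Si](C)(C)OC[C@H](C)[C@H]1O[C@@H](c2cc(ccc2OCc2ccccc2)[N+](=O)[O-])C(C)=C[C@@H]1O | intermediate
16 | (2R,3S,5S,6R)-6-[2-(benzyloxy)-5-nitrophenyl]-2-[(2S)-1-{[tert-butyl(dimethyl)silyl]oxy}propan-2-yl]-5-methyloxan-3-ol | CC(C)(C)[Si](C)(C)OC[C@H](C)[C@H]1O[C@@H](c2cc(ccc2OCc2ccccc2)[N+](=O)[O-])[C@@H](C)C[C@@H]1O | intermediate
17 | tert-butyl{(2S)-2-[(2R,3S,5S,6R)-6-(2-benzyloxy-5-nitrophenyl)-3-methoxy-5-methyloxan-2-yl]propoxy}dimethylsilane | CC(C)(C)[Si](C)(C)OC[C@H](C)[C@H]1O[C@@H](c2cc(ccc2OCc2ccccc2)[N+](=O)[O-])[C@@H](C)C[C@@H]1OC | intermediate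
18 | 4-amino-2-[(2R,4S,5R,6S)-7-{[tert-butyl(dimethyl)silyl]oxy}-5-hydroxy-4-methoxy-2,6-dimethylheptyl]phenol, formed in the flask | CO[C@@H](C[C@H](C)Cc1cc(N)ccc1O)[C@H](O)[C@@H](C)CO[Si](C)(C)C(C)(C)C | intermediate
19 | tert-butyl N-{4-hydroxy-3-[(2R,4S,5R,6S)-7-{[tert-butyl(dimethyl)silyl]oxy}-5-hydroxy-4-methoxy-2,6-dimethylheptyl]phenyl}carbamate | CO[C@@H](C[C@H](C)Cc1cc(NC(=O)OC(C)(C)C)ccc1O)[C@H](O)[C@@H](C)CO[Si](C)(C)C(C)(C)C | intermediate
20 | tris-TBS ether of 19 (O17, O11 and O9 silylated) | CO[C@@H](C[C@H](C)Cc1cc(NC(=O)OC(C)(C)C)ccc1O[Si](C)(C)C(C)(C)C)[C@H](O[Si](C)(C)C(C)(C)C)[C@@H](C)CO[Si](C)(C)C(C)(C)C | intermediate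
21 | C9 primary alcohol (O17 and O11 TBS ethers, NHBoc) | CO[C@@H](C[C@H](C)Cc1cc(NC(=O)OC(C)(C)C)ccc1O[Si](C)(C)C(C)(C)C)[C@H](O[Si](C)(C)C(C)(C)C)[C@@H](C)CO | intermediate
22 | C9 aldehyde (O17 and O11 TBS ethers, NHBoc) | CO[C@@H](C[C@H](C)Cc1cc(NC(=O)OC(C)(C)C)ccc1O[Si](C)(C)C(C)(C)C)[C@H](O[Si](C)(C)C(C)(C)C)[C@@H](C)C=O | intermediate
23 | (E)-C8=C9 enal with C7 aldehyde and C8 methyl (O17 and O11 TBS ethers, NHBoc) | CO[C@@H](C[C@H](C)Cc1cc(NC(=O)OC(C)(C)C)ccc1O[Si](C)(C)C(C)(C)C)[C@H](O[Si](C)(C)C(C)(C)C)[C@@H](C)/C=C(\C)C=O | intermediate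
24 | (6S,7S)-6-methoxy-7-hydroxy compound with C5=C4 vinyl group (O17 and O11 TBS ethers, NHBoc) | CO[C@@H](C[C@H](C)Cc1cc(NC(=O)OC(C)(C)C)ccc1O[Si](C)(C)C(C)(C)C)[C@H](O[Si](C)(C)C(C)(C)C)[C@@H](C)/C=C(\C)[C@H](O)[C@@H](OC)C=C | intermediate
25 | diethyl methylmalonate | CCOC(=O)C(C)C(=O)OCC | starting material
26 | diethyl 2-(diiodomethyl)-2-methylmalonate | CCOC(=O)C(C)(C(I)I)C(=O)OCC | intermediate
27 | (E)-3-iodo-2-methylprop-2-enoic acid | C/C(=C\I)C(=O)O | intermediate
28 | tert-butyl (E)-3-iodo-2-methylprop-2-enoate | C/C(=C\I)C(=O)OC(C)(C)C | intermediate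
29 | C4 9-borabicyclo[3.3.1]nonan-9-yl adduct of 24 (C7 hydroxyl as its 9-BBN borinate), formed in the flask | CO[C@@H](C[C@H](C)Cc1cc(NC(=O)OC(C)(C)C)ccc1O[Si](C)(C)C(C)(C)C)[C@H](O[Si](C)(C)C(C)(C)C)[C@@H](C)/C=C(\C)[C@H](OB1C2CCCC1CCC2)[C@@H](OC)CCB1C2CCCC1CCC2 | intermediate
30 | tert-butyl (2E,6S,7S,8E,10S,11R,12S,14R)-15-{5-[(tert-butoxycarbonyl)amino]-2-[(tert-butyldimethylsilyl)oxy]phenyl}-11-[(tert-butyldimethylsilyl)oxy]-7-hydroxy-6,12-dimethoxy-2,8,10,14-tetramethylpentadeca-2,8-dienoate | CO[C@@H](C[C@H](C)Cc1cc(NC(=O)OC(C)(C)C)ccc1O[Si](C)(C)C(C)(C)C)[C@H](O[Si](C)(C)C(C)(C)C)[C@@H](C)/C=C(\C)[C@H](O)[C@@H](OC)CC/C=C(\C)C(=O)OC(C)(C)C | intermediate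
31 | trimethylsilyl carbamate, trimethylsilyl ester and C7 trimethylsilyl ether derived from 30, formed in the flask | CO[C@@H](C[C@H](C)Cc1cc(NC(=O)O[Si](C)(C)C)ccc1O[Si](C)(C)C(C)(C)C)[C@H](O[Si](C)(C)C(C)(C)C)[C@@H](C)/C=C(\C)[C@H](O[Si](C)(C)C)[C@@H](OC)CC/C=C(\C)C(=O)O[Si](C)(C)C | intermediate
32 | (2E,6S,7S,8E,10S,11R,12S,14R)-15-{5-amino-2-[(tert-butyldimethylsilyl)oxy]phenyl}-11-[(tert-butyldimethylsilyl)oxy]-7-hydroxy-6,12-dimethoxy-2,8,10,14-tetramethylpentadeca-2,8-dienoic acid | CO[C@@H](C[C@H](C)Cc1cc(N)ccc1O[Si](C)(C)C(C)(C)C)[C@H](O[Si](C)(C)C(C)(C)C)[C@@H](C)/C=C(\C)[C@H](O)[C@@H](OC)CC/C=C(\C)C(=O)O | intermediate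
33 | 7-O-decarbamoyl-11,17-bis-O-(tert-butyldimethylsilyl) derivative of 36 | CO[C@H]1C[C@H](C)Cc2cc(ccc2O[Si](C)(C)C(C)(C)C)NC(=O)/C(C)=C/CC[C@H](OC)[C@@H](O)/C(C)=C/[C@H](C)[C@H]1O[Si](C)(C)C(C)(C)C | intermediate
34 | N-(trichloroacetyl)carbamate at O7 of 33, formed in the flask | CO[C@H]1C[C@H](C)Cc2cc(ccc2O[Si](C)(C)C(C)(C)C)NC(=O)/C(C)=C/CC[C@H](OC)[C@@H](OC(=O)NC(=O)C(Cl)(Cl)Cl)/C(C)=C/[C@H](C)[C@H]1O[Si](C)(C)C(C)(C)C | intermediate
35 | 11,17-bis-O-(tert-butyldimethylsilyl) derivative of 36 | CO[C@H]1C[C@H](C)Cc2cc(ccc2O[Si](C)(C)C(C)(C)C)NC(=O)/C(C)=C/CC[C@H](OC)[C@@H](OC(N)=O)/C(C)=C/[C@H](C)[C@H]1O[Si](C)(C)C(C)(C)C | intermediate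
36 | CNP0544610.1: 19-membered lactam, (2E,8E), 6S,7S,10S,11R,12S,14R, C7 carbamate, free C11 and C17 hydroxyls | CO[C@H]1C[C@H](C)Cc2cc(ccc2O)NC(=O)/C(C)=C/CC[C@H](OC)[C@@H](OC(N)=O)/C(C)=C/[C@H](C)[C@H]1O | target

## Step count and least certain steps

Total: 25 steps. Longest linear sequence: 22 steps (steps 1 to 17 and 21 to 25, from 1). Steps 18 to 20 form a three-step side branch to 28.

Step 7 (key step). The likely failure is over-reaction: a second bromination of the electron-rich 2-arylfuran or of the enolisable product, or acid-induced loss of the silyl group if the buffer is exhausted. Incomplete ring closure of the aryl ketone would not matter, because step 8 collects both tautomers. Fallback, from 11 back to 13: oxidise in two stages. Bromine in methanol over Na2CO3 at −40 °C (or anodic methoxylation) should give the 2,5-dimethoxy-2,5-dihydrofuran F1, which is stable and can be purified. Dilute aqueous acid in acetone then hydrolyses both acetal carbons and lets the C11 hydroxyl close onto C15 to give 13.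

Step 10. The likely failure is poor facial selectivity or a stalled hydrogenation: the C12 hydroxyl is pseudo-equatorial and may bind iridium only weakly, the alkene is trisubstituted and flanked by the aryl group, and the nitro group can compete as a ligand. Fallback, from 15 back to 19: methylate 15 as in step 11 to the allylic methyl ether F2 and rely on steric control instead. Hydrogenation over Pd(OH)2/C, first at 1 bar without acid so that H2 adds to the alkene face opposite the aryl group, then with AcOH at 4 bar and Boc2O as in step 12, should give 19 directly.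

Step 12. The likely failure is incomplete cleavage of the ring C15–O bond, since a cyclic benzylic dialkyl ether reacts far more slowly than the nitro group and the benzyl ether, together with catalyst poisoning by the aminophenol. Fallback, from 17 back to 19: hydrogenate briefly (H2 1 bar, Pd/C, EtOAc, Boc2O present) to the ring-intact N-Boc aminophenol F3. Then open the ring by ionic reduction with Et3SiH and BF3·OEt2 in CH2Cl2 at −40 °C, where the free ortho phenol lets C15 ionise as an ortho-quinone methide that the silane reduces. Re-acylate with Boc2O if the carbamate is partly lost.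

Step 17. The likely failure is insufficient reagent control over the enal face in the presence of the C10 centre, or partial loss of the Z geometry of the metallated allyl ether, which would lower the syn selectivity. Fallback, from 23 back to 24: an auxiliary-controlled syn-glycolate aldol reaction of 23 with (R)-4-benzyl-3-(methoxyacetyl)-1,3-oxazolidin-2-one (Bu2BOTf, Et3N) should give the imide F4. AlMe3 with N,O-dimethylhydroxylamine hydrochloride converts it into the N-methoxy-N-methylamide F5, and i-Bu2AlH at −78 °C gives the α-methoxy-β-hydroxy aldehyde F6. Methylenation with Ph3P=CH2 then gives 24.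

Step 23. The likely failure is oligomerisation or acylation of the free C7 hydroxyl, if the aniline reacts too slowly with the activated acid at the dilution required. Fallback, from 24 back to 33: make the amide first and close the ring at C3–C4. TMSOTf with 2,6-lutidine removes the Boc group of 24 to give the aniline F7. Carbodiimide coupling (EDC, HOAt) with the acid 27 gives the (E)-3-iodo-2-methylacrylanilide F8. Hydroboration of the vinyl group with 9-BBN, followed by an intramolecular B-alkyl Suzuki–Miyaura coupling at high dilution (Pd(dppf)Cl2, AsPh3, Cs2CO3, DMF–THF–H2O), should give 33.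

## Further compounds

F1 | step 7 | (1R,2S)-1-{5-[2-(benzyloxy)-5-nitrophenyl]-2,5-dimethoxy-4-methyl-2,5-dihydrofuran-2-yl}-3-[(tert-butyldimethylsilyl)oxy]-2-methylpropan-1-ol (both acetal carbons as mixtures) | CC(C)(C)[Si](C)(C)OC[C@H](C)[C@@H](O)C1(OC)C=C(C)C(OC)(c2cc(ccc2OCc2ccccc2)[N+](=O)[O-])O1
F2 | step 10 | C12 methyl ether of 15 (3,6-dihydro-2H-pyran, alkene intact) | CC(C)(C)[Si](C)(C)OC[C@H](C)[C@H]1O[C@@H](c2cc(ccc2OCc2ccccc2)[N+](=O)[O-])C(C)=C[C@@H]1OC
F3 | step 12 | tert-butyl N-{4-hydroxy-3-[(2R,3S,5S,6R)-oxan-2-yl]phenyl}carbamate analogue of 17 (nitro reduced and Boc-protected, benzyl removed, ring intact) | CC(C)(C)[Si](C)(C)OC[C@H](C)[C@H]1O[C@@H](c2cc(NC(=O)OC(C)(C)C)ccc2O)[C@@H](C)C[C@@H]1OC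
F4 | step 17 | syn-glycolate aldol adduct of 23 (C5 acyl oxazolidinone, 6S-OMe, 7S-OH in target terms) | CO[C@@H](C[C@H](C)Cc1cc(NC(=O)OC(C)(C)C)ccc1O[Si](C)(C)C(C)(C)C)[C@H](O[Si](C)(C)C(C)(C)C)[C@@H](C)/C=C(\C)[C@H](O)[C@@H](OC)C(=O)N1[C@H](Cc2ccccc2)COC1=O
F5 | step 17 | C5 N-methoxy-N-methylamide derived from F4 | CO[C@@H](C[C@H](C)Cc1cc(NC(=O)OC(C)(C)C)ccc1O[Si](C)(C)C(C)(C)C)[C@H](O[Si](C)(C)C(C)(C)C)[C@@H](C)/C=C(\C)[C@H](O)[C@@H](OC)C(=O)N(C)OC
F6 | step 17 | C5 aldehyde derived from F5 | CO[C@@H](C[C@H](C)Cc1cc(NC(=O)OC(C)(C)C)ccc1O[Si](C)(C)C(C)(C)C)[C@H](O[Si](C)(C)C(C)(C)C)[C@@H](C)/C=C(\C)[C@H](O)[C@@H](OC)C=O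
F7 | step 23 | free aniline derived from 24 | CO[C@@H](C[C@H](C)Cc1cc(N)ccc1O[Si](C)(C)C(C)(C)C)[C@H](O[Si](C)(C)C(C)(C)C)[C@@H](C)/C=C(\C)[C@H](O)[C@@H](OC)C=C
F8 | step 23 | (E)-3-iodo-2-methylprop-2-enamide of F7 | CO[C@@H](C[C@H](C)Cc1cc(NC(=O)/C(C)=C/I)ccc1O[Si](C)(C)C(C)(C)C)[C@H](O[Si](C)(C)C(C)(C)C)[C@@H](C)/C=C(\C)[C@H](O)[C@@H](OC)C=C
A1 | alternative 1 | seco N-(furan-2-yl) amide with terminal alkynyl phenyl sulfone (C11 TBS ether, C7 carbamate) | CO[C@@H](C[C@H](C)CC#CS(=O)(=O)c1ccccc1)[C@H](O[Si](C)(C)C(C)(C)C)[C@@H](C)/C=C(\C)[C@H](OC(N)=O)[C@@H](OC)CC/C=C(\C)C(=O)Nc1ccco1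
A2 | alternative 1 | 19-membered lactam with phenylsulfonyl on C21 (C11 TBS ether, free C17 phenol) | CO[C@H]1C[C@H](C)Cc2c(S(=O)(=O)c3ccccc3)c(ccc2O)NC(=O)/C(C)=C/CC[C@H](OC)[C@@H](OC(N)=O)/C(C)=C/[C@H](C)[C@H]1O[Si](C)(C)C(C)(C)C
A3 | alternative 2 | seco primary amide with C20 aryl bromide (C11 TBS ether, C17 methoxymethyl ether, free C7 hydroxyl) | CO[C@@H](C[C@H](C)Cc1cc(Br)ccc1OCOC)[C@H](O[Si](C)(C)C(C)(C)C)[C@@H](C)/C=C(\C)[C@H](O)[C@@H](OC)CC/C=C(\C)C(N)=O
A4 | alternative 2 | 19-membered lactam with free C7 hydroxyl (C11 TBS ether, C17 methoxymethyl ether) | CO[C@H]1C[C@H](C)Cc2cc(ccc2OCOC)NC(=O)/C(C)=C/CC[C@H](OC)[C@@H](O)/C(C)=C/[C@H](C)[C@H]1O[Si](C)(C)C(C)(C)C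
A5 | alternative 3 | anilide of (E)-2-methylpenta-2,4-dienoic acid with C6 vinyl group (bis-TBS ether, C7 carbamate) | CO[C@@H](C[C@H](C)Cc1cc(NC(=O)/C(C)=C/C=C)ccc1O[Si](C)(C)C(C)(C)C)[C@H](O[Si](C)(C)C(C)(C)C)[C@@H](C)/C=C(\C)[C@H](OC(N)=O)[C@@H](OC)C=C
A6 | alternative 3 | 4,5-didehydro macrolactam (bis-TBS ether, 4E isomer drawn) | CO[C@H]1C[C@H](C)Cc2cc(ccc2O[Si](C)(C)C(C)(C)C)NC(=O)/C(C)=C/C=C/[C@H](OC)[C@@H](OC(N)=O)/C(C)=C/[C@H](C)[C@H]1O[Si](C)(C)C(C)(C)C
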